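**Retrosynthetic overview**
1. Target 29 ⇐ angeloylation of C1 alcohol 26. The cyclobutane and cyclohexenone of 26 come from one semipinacol 1,2-shift (bicyclo[2.2.1] → bicyclo[3.1.1] ring contraction) of the endo-amino bridgehead silyl ether 23.
2. 23 ⇐ nitro cycloadduct 22 ⇐ intramolecular Diels–Alder of a 5,5-disubstituted 1-silyloxycyclopentadiene with a tethered (E)-nitroalkene (norbornene and seven-membered ring together).
3. Tether ⇐ Evans–Tishchenko reduction (anti-1,3-diol, installs the epoxy ester) of the aldol adduct of methyl ketone 8 and aldehyde 12; nitroalkene ⇐ nitration of the vinyl group.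
4. Quaternary C11 of 8 ⇐ asymmetric epoxidation and semipinacol ring expansion of alkenylcyclobutanol 4 (cyclobutane → cyclopentanone).
5. Ring order: five-membered ring (ring expansion) → norbornene plus seven-membered ring (cycloaddition) → four- and six-membered rings (1,2-shift).

Assumption: core carbons are labelled C1–C11 in the order they appear in the target SMILES (C1 bears the angelate, C3 the epoxy ester, C7 is the ketone carbon, C11 the methyl-bearing quaternary carbon), and the epoxy ester is read as (2S,3R)-2,3-dimethyloxirane-2-carboxylate (methyl groups cis).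

**Route**

Step 1
Reactants: 1 (E)-2-bromobut-2-ene; 2 3-methylcyclobutan-1-one
Product: 4 1-[(E)-but-2-en-2-yl]-3-methylcyclobutan-1-ol (cis/trans mixture), via alkenyllithium 3 (not isolated)
Conditions: t-BuLi (2 equiv), Et2O, −78 °C; then 2, −78 → 0 °C; H2O
Reagents that add atoms: none
Why: Bromine–lithium exchange keeps the alkene geometry and the alkenyllithium adds 1,2 to the strained ketone (organolithium carbonyl addition); the ring cis/trans ratio is irrelevant because that carbon becomes sp2 in step 3.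

Step 2
Reactants: 4 1-[(E)-but-2-en-2-yl]-3-methylcyclobutan-1-ol
Product: 6 (2S)-2-[(1S)-1-hydroxyethyl]-2,4-dimethylcyclopentan-1-one (both epimers at ring carbon 4), via epoxide 5 (not isolated)
Conditions: L-fructose-derived Shi ketone (1,2:4,5-di-O-isopropylidene-β-L-erythro-2,3-hexodiulo-2,6-pyranose, 30 mol%), Oxone (KHSO5), K2CO3, Bu4NHSO4, MeCN–CH2(OMe)2–aq. Na2B4O7, 0 °C; extract; then BF3·OEt2 (10 mol%), CH2Cl2, −78 °C
Reagents that add atoms: potassium peroxymonosulfate, [K+].[O-]S(=O)(=O)OO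
Why: Shi asymmetric epoxidation of the trisubstituted (E)-alkene (spiro transition state, this ketone enantiomer gives the (2R,3S)-epoxide) is followed by a stereospecific semipinacol ring expansion in which a cyclobutane C–C bond migrates anti to the breaking tertiary C–O bond, setting the quaternary centre with inversion.

Step 3
Reactants: 6 (2S)-2-[(1S)-1-hydroxyethyl]-2,4-dimethylcyclopentan-1-one
Product: 8 (5S)-5-acetyl-3,5-dimethylcyclopent-2-en-1-one, via diketone 7 (not isolated)
Conditions: IBX (4 equiv), DMSO, 25 °C then 75 °C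
Reagents that add atoms: none
Why: IBX oxidises the secondary alcohol and then dehydrogenates the only α,β-position that carries hydrogens on both carbons (IBX-mediated ketone dehydrogenation), which also removes the stereorandom ring carbon.

Step 4
Reactants: 9 1-chloro-3-methylbut-2-ene; 10 N,N-dimethylformamide
Product: 12 2,2-dimethylbut-3-enal, via prenylmagnesium chloride 11 (not isolated)
Conditions: Mg, THF, 0 °C; then 10, −20 → 0 °C; aq. HCl
Reagents that add atoms: none
Why: The prenyl Grignard reagent attacks the formamide through its γ-carbon (SE2′, six-membered transition state) and hydrolysis gives the α,α-dimethyl aldehyde (Bouveault-type formylation).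

Step 5
Reactants: 8 (5S)-5-acetyl-3,5-dimethylcyclopent-2-en-1-one; 12 2,2-dimethylbut-3-enal
Product: 14 (5S)-5-[(3R)-3-hydroxy-4,4-dimethylhex-5-enoyl]-3,5-dimethylcyclopent-2-en-1-one, via boron enolate 13 (not isolated)
Conditions: (−)-Ipc2BCl, Et3N, Et2O, 0 °C; then 12, −78 → −20 °C; H2O2, MeOH, pH 7 buffer, 0 °C
Reagents that add atoms: none
Why: Only the acetyl group can be enolised, and the diisopinocampheylboron enolate of a methyl ketone adds to the re face of the non-enolisable aldehyde under reagent control (boron-mediated asymmetric aldol reaction), giving the (3R)-carbinol.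

Step 6
Reactants: 15 (E)-2-methylbut-2-en-1-ol
Product: 16 [(2R,3R)-2,3-dimethyloxiran-2-yl]methanol
Conditions: Ti(OiPr)4 (10 mol%), D-(−)-diethyl tartrate (12 mol%), t-BuOOH, 4 Å MS, CH2Cl2, −20 °C
Reagents that add atoms: tert-butyl hydroperoxide, CC(C)(C)OO
Why: Sharpless asymmetric epoxidation, in which the D-(−)-tartrate complex delivers oxygen to the alkene face that gives the (2R,3R)-epoxy alcohol.

Step 7
Reactants: 16 [(2R,3R)-2,3-dimethyloxiran-2-yl]methanol
Product: 17 (2S,3R)-2,3-dimethyloxirane-2-carbaldehyde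
Conditions: TEMPO (10 mol%), PhI(OAc)2, CH2Cl2, 23 °C; used as a solution
Reagents that add atoms: none
Why: Oxoammonium-mediated alcohol oxidation stops at the aldehyde and leaves the epoxide and both stereocentres untouched (the C2 descriptor changes only through priorities).

Step 8
Reactants: 14 (5S)-5-[(3R)-3-hydroxy-4,4-dimethylhex-5-enoyl]-3,5-dimethylcyclopent-2-en-1-one; 17 (2S,3R)-2,3-dimethyloxirane-2-carbaldehyde
Product: 18 (1R,3R)-1-hydroxy-4,4-dimethyl-1-[(1S)-1,4-dimethyl-2-oxocyclopent-3-en-1-yl]hex-5-en-3-yl (2S,3R)-2,3-dimethyloxirane-2-carboxylate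
Conditions: SmI2 (30 mol%) premixed with 17 (4 equiv), THF, −10 °C; then 14, −10 °C
Reagents that add atoms: none
Why: Evans–Tishchenko reduction, in which the samarium-bound hemiacetal of the C3 hydroxyl delivers hydride intramolecularly to the C1 ketone through a chair-like transition state, giving the 1,3-anti (1R) alcohol and leaving the aldehyde as the C3 ester.

Step 9
Reactants: 18 hydroxy ester from step 8
Product: 19 (1R,3R)-4,4-dimethyl-1-[(1S)-1,4-dimethyl-2-oxocyclopent-3-en-1-yl]-1-(triethylsilyloxy)hex-5-en-3-yl (2S,3R)-2,3-dimethyloxirane-2-carboxylate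
Conditions: Et3SiOTf, 2,6-lutidine, CH2Cl2, −78 °C
Reagents that add atoms: triethylsilyl trifluoromethanesulfonate, CC[Si](CC)(CC)OS(=O)(=O)C(F)(F)F
Why: Low-temperature O-silylation (silyl ether protection) masks the C1 hydroxyl so that it cannot add to the nitroalkene made next; the weak base does not enolise the enone.

Step 10
Reactants: 19 silyl ether from step 9
Product: 20 (1R,3R,5E)-4,4-dimethyl-1-[(1S)-1,4-dimethyl-2-oxocyclopent-3-en-1-yl]-6-nitro-1-(triethylsilyloxy)hex-5-en-3-yl (2S,3R)-2,3-dimethyloxirane-2-carboxylate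
Conditions: AgNO2 (3 equiv), TEMPO (0.4 equiv), 4 Å MS, ClCH2CH2Cl, 70 °C
Reagents that add atoms: silver nitrite, [Ag+].[O-]N=O
Why: Radical nitration of alkenes, in which NO2 adds to the terminal carbon of the electron-richer monosubstituted alkene, TEMPO traps the radical and elimination gives the (E)-nitroalkene, while the electron-poor trisubstituted enone is left alone.

Step 11
Reactants: 20 nitroalkene from step 10
Product: 22 6-endo-nitro-1,7-bis(triethylsilyloxy) tricyclic cycloadduct (1R,3R,5R,6R,7R,10R,11S), via silyl dienol ether 21 (not isolated)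
Conditions: Et3SiOTf, i-Pr2NEt, CH2Cl2, −78 → 23 °C; then PhMe, 60 °C
Reagents that add atoms: triethylsilyl trifluoromethanesulfonate, CC[Si](CC)(CC)OS(=O)(=O)C(F)(F)F
Why: γ-Deprotonation of the O-silylated enone gives the 1-silyloxycyclopentadiene, whose most nucleophilic terminus C10 bonds to the electrophilic carbon C5 of the tethered nitroalkene in an intramolecular Diels–Alder reaction; the tether fixes the diene face (C5, C7 and C10 relative to C11) and the (E)-geometry places the nitro group endo at C6.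

Step 12
Reactants: 22 nitro cycloadduct from step 11
Product: 23 6-endo-amino-1,7-bis(triethylsilyloxy) tricycle (1R,3R,5R,6R,7R,10R,11S)
Conditions: Zn dust, AcOH, THF, 0 → 23 °C
Reagents that add atoms: none
Why: Dissolving-metal reduction of the secondary nitro group gives the amine with C6 unchanged, and is run before any desilylation so that the β-silyloxy nitro unit cannot undergo retro-Henry cleavage.

Step 13
Reactants: 23 amine from step 12
Product: 26 C1 alcohol of the tricyclic enone core (1R,3R,5S,6R,10R,11R) carrying the C3 epoxy ester, via diazonium acetate 24 (not isolated), via silyl ether enone 25 (not isolated)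
Conditions: NaNO2, AcOH–H2O–THF (3:1:1), 0 °C, 1 h; then 23 °C, 8 h
Reagents that add atoms: none
Why: Proposed new method: diazotisation gives a 6-endo diazonium ion whose C–N bond is nearly antiperiplanar (about 155°) to the C7–C11 bridge bond, so lone-pair push from the bridgehead silyloxy oxygen drives a 1,2-shift of C11 from C7 to C6 (inversion at C6, retention at C11) with loss of N2, creating the cyclobutane and the C7 ketone conjugated with C8=C9, after which the aqueous acid removes both silyl groups; the closest known reaction type is the Tiffeneau–Demjanov (pinacol-type) rearrangement of β-amino alcohols, here used in the strain-increasing bicyclo[2.2.1] to bicyclo[3.1.1] direction, which has not been shown on such a substrate.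

Step 14
Reactants: 26 C1 alcohol from step 13; 27 angelic acid ((Z)-2-methylbut-2-enoic acid)
Product: 29 target CNP0149458.1, via mixed anhydride 28 (not isolated)
Conditions: 27, 2,4,6-trichlorobenzoyl chloride, Et3N, PhMe, 23 °C; then 26, PhMe, 80 °C (no DMAP)
Reagents that add atoms: none
Why: Yamaguchi-type esterification through the mixed anhydride without a nucleophilic catalyst acylates the hindered C1 alcohol while keeping the (Z)-geometry of the angelate; no stereocentre is touched.

**Compound list**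
1 | (E)-2-bromobut-2-ene | C/C=C(\C)Br | starting material
2 | 3-methylcyclobutan-1-one | CC1CC(=O)C1 | starting material
3 | (Z)-but-2-en-2-yllithium | C/C=C(\C)[Li] | intermediate
4 | 1-[(E)-but-2-en-2-yl]-3-methylcyclobutan-1-ol (cis/trans mixture on the ring) | C/C=C(\C)C1(O)CC(C)C1 | intermediate
5 | 1-[(2R,3S)-2,3-dimethyloxiran-2-yl]-3-methylcyclobutan-1-ol | C[C@@H]1O[C@@]1(C)C1(O)CC(C)C1 | intermediate
6 | (2S)-2-[(1S)-1-hydroxyethyl]-2,4-dimethylcyclopentan-1-one (both epimers at ring carbon 4) | C[C@H](O)[C@]1(C)CC(C)CC1=O | intermediate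
7 | (2S)-2-acetyl-2,4-dimethylcyclopentan-1-one (both epimers at ring carbon 4) | CC(=O)[C@]1(C)CC(C)CC1=O | intermediate
8 | (5S)-5-acetyl-3,5-dimethylcyclopent-2-en-1-one | CC(=O)[C@]1(C)CC(C)=CC1=O | intermediate
9 | 1-chloro-3-methylbut-2-ene | CC(C)=CCCl | starting material
10 | N,N-dimethylformamide | CN(C)C=O | starting material
11 | (3-methylbut-2-en-1-yl)magnesium chloride | CC(C)=CC[Mg]Cl | intermediate
12 | 2,2-dimethylbut-3-enal | C=CC(C)(C)C=O | intermediate
13 | O-[(−)-diisopinocampheylboryl] enolate of 8 (boron on the acetyl-derived enol oxygen) | C=C(OB([C@@H]2C[C@@H]3C[C@H]([C@H]2C)C3(C)C)[C@@H]2C[C@@H]3C[C@H]([C@H]2C)C3(C)C)[C@]1(C)CC(C)=CC1=O | intermediate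
14 | (5S)-5-[(3R)-3-hydroxy-4,4-dimethylhex-5-enoyl]-3,5-dimethylcyclopent-2-en-1-one | O=C(C[C@@H](O)C(C)(C)C=C)[C@]1(C)CC(C)=CC1=O | intermediate
15 | (E)-2-methylbut-2-en-1-ol | C/C=C(\C)CO | starting material
16 | [(2R,3R)-2,3-dimethyloxiran-2-yl]methanol | OC[C@@]1(C)O[C@@H]1C | intermediate
17 | (2S,3R)-2,3-dimethyloxirane-2-carbaldehyde | O=C[C@@]1(C)O[C@@H]1C | intermediate
18 | (1R,3R)-1-hydroxy-4,4-dimethyl-1-[(1S)-1,4-dimethyl-2-oxocyclopent-3-en-1-yl]hex-5-en-3-yl (2S,3R)-2,3-dimethyloxirane-2-carboxylate | O[C@H](C[C@@H](OC(=O)[C@@]2(C)O[C@@H]2C)C(C)(C)C=C)[C@]1(C)CC(C)=CC1=O | intermediate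
19 | (1R,3R)-4,4-dimethyl-1-[(1S)-1,4-dimethyl-2-oxocyclopent-3-en-1-yl]-1-(triethylsilyloxy)hex-5-en-3-yl (2S,3R)-2,3-dimethyloxirane-2-carboxylate | CC[Si](CC)(CC)O[C@H](C[C@@H](OC(=O)[C@@]2(C)O[C@@H]2C)C(C)(C)C=C)[C@]1(C)CC(C)=CC1=O | intermediate
20 | (1R,3R,5E)-4,4-dimethyl-1-[(1S)-1,4-dimethyl-2-oxocyclopent-3-en-1-yl]-6-nitro-1-(triethylsilyloxy)hex-5-en-3-yl (2S,3R)-2,3-dimethyloxirane-2-carboxylate | CC[Si](CC)(CC)O[C@H](C[C@@H](OC(=O)[C@@]2(C)O[C@@H]2C)C(C)(C)/C=C/[N+](=O)[O-])[C@]1(C)CC(C)=CC1=O | intermediate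
21 | (1R,3R,5E)-4,4-dimethyl-1-[(1S)-1,4-dimethyl-2-(triethylsilyloxy)cyclopenta-2,4-dien-1-yl]-6-nitro-1-(triethylsilyloxy)hex-5-en-3-yl (2S,3R)-2,3-dimethyloxirane-2-carboxylate | CC[Si](CC)(CC)O[C@H](C[C@@H](OC(=O)[C@@]2(C)O[C@@H]2C)C(C)(C)/C=C/[N+](=O)[O-])[C@]1(C)C=C(C)C=C1O[Si](CC)(CC)CC | intermediate
22 | nitro cycloadduct (1R,3R,5R,6R,7R,10R,11S): norbornene with bridgeheads C7 (OSiEt3) and C10, one-carbon bridge C11 (CH3), alkene C8=C9 (CH3), C6 (endo-NO2) and C5; seven-membered ring C11–C1(OSiEt3)–C2–C3(epoxy ester)–C4(CH3)2–C5 attached exo at C5 | CC[Si](CC)(CC)O[C@@H]1C[C@@H](OC(=O)[C@@]2(C)O[C@@H]2C)C(C)(C)[C@@H]2[C@@H]([N+](=O)[O-])[C@@]3(O[Si](CC)(CC)CC)C=C(C)[C@@H]2[C@]31C | intermediate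
23 | 6-endo-amine corresponding to 22 (same configuration) | CC[Si](CC)(CC)O[C@@H]1C[C@@H](OC(=O)[C@@]2(C)O[C@@H]2C)C(C)(C)[C@@H]2[C@@H](N)[C@@]3(O[Si](CC)(CC)CC)C=C(C)[C@@H]2[C@]31C | intermediate
24 | 6-endo-diazonium acetate corresponding to 23 | CC[Si](CC)(CC)O[C@@H]1C[C@@H](OC(=O)[C@@]2(C)O[C@@H]2C)C(C)(C)[C@@H]2[C@@H]([N+]#N)[C@@]3(O[Si](CC)(CC)CC)C=C(C)[C@@H]2[C@]31C.CC(=O)[O-] | intermediate
25 | C1 triethylsilyl ether of 26 (1R,3R,5S,6R,10R,11R) | CC[Si](CC)(CC)O[C@@H]1C[C@@H](OC(=O)[C@@]2(C)O[C@@H]2C)C(C)(C)[C@@H]2[C@H]3C(=O)C=C(C)[C@@H]2[C@]31C | intermediate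
26 | tricyclic enone C1 alcohol (1R,3R,5S,6R,10R,11R): target without the angeloyl group | O[C@@H]1C[C@@H](OC(=O)[C@@]2(C)O[C@@H]2C)C(C)(C)[C@@H]2[C@H]3C(=O)C=C(C)[C@@H]2[C@]31C | intermediate
27 | angelic acid, (Z)-2-methylbut-2-enoic acid | C/C=C(/C)C(=O)O | starting material
28 | angelic 2,4,6-trichlorobenzoic anhydride | C/C=C(/C)C(=O)OC(=O)c1c(Cl)cc(Cl)cc1Cl | intermediate
29 | CNP0149458.1 | C/C=C(/C)C(=O)O[C@@H]1C[C@@H](OC(=O)[C@@]2(C)O[C@@H]2C)C(C)(C)[C@@H]2[C@H]3C(=O)C=C(C)[C@@H]2[C@]31C | target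

**Totals**
Total step count: 14. Longest linear sequence: 11 (steps 1, 2, 3, 5, 8, 9, 10, 11, 12, 13, 14).

**Steps most likely to fail**

Step 13 (the proposed ring contraction). The diazonium ion may ionise without participation, giving vinyl (C8) shift, solvolysis or elimination. The fallback uses known chemistry, sets out from 19 and comes back at 26. Dehydrogenative borylation of the vinyl group of 19 (B2pin2, trans-RhCl(CO)(PPh3)2, PhMe–MeCN, 80 °C) gives the (E)-alkenylboronate F1. Et3SiOTf/i-Pr2NEt converts it into the silyl dienol ether F2, which on heating (PhMe, 130 °C) undergoes the same tether-controlled intramolecular Diels–Alder reaction to the 6-endo-boronate F3. NaBO3·4H2O (THF–H2O) oxidises the C–B bond with retention to the 6-endo-alcohol F4, and MsCl/Et3N gives the 6-endo-mesylate F5. Bu4NF (THF, 0 °C) removes the silyl groups, and the bridgehead alkoxide triggers the classical base-induced pinacol-type rearrangement of a 2-hydroxy sulfonate (the antiperiplanar C7–C11 bond migrates, mesylate leaves), giving 26.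

Step 11 (silyl dienol ether formation and cycloaddition). Risks are deprotonation at the C9 methyl instead of C10, decomposition of the nitroalkene, and slow closure of the seven-membered ring. The fallback sets out from 20 and comes back at 22. LiN(SiMe3)2 (THF, −78 °C) forms the extended dienolate, which adds through C10 to the tethered nitroalkene (intramolecular vinylogous Michael addition) to give, after protonation, the bicyclic nitro enone F6. i-Pr2NEt/Et3SiOTf (CH2Cl2, −78 → 0 °C) then closes the C6–C7 bond by intramolecular nitro-aldol (Henry) addition to the silyl-activated ketone and traps the bridgehead oxygen as its triethylsilyl ether, giving 22 (the endo-nitro epimer, trans to C4, is the thermodynamic one).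

Step 8 (Evans–Tishchenko reduction with the epoxy aldehyde). The hindered C1 ketone may react slowly and the α-epoxy aldehyde may be opened by samarium or cause acyl migration. The fallback sets out from 14 and comes back at 19. Evans–Tishchenko reduction with acetaldehyde (SmI2 cat., THF, −10 °C) gives the 1,3-anti hydroxy acetate F7. Et3SiOTf/2,6-lutidine gives the silyl ether acetate F8, and K2CO3/MeOH removes the acetate to give the C3 alcohol F9. Aldehyde 17 is oxidised (NaClO2, NaH2PO4, 2-methylbut-2-ene, t-BuOH–H2O) to (2S,3R)-2,3-dimethyloxirane-2-carboxylic acid F10, which is coupled with F9 (2,4,6-trichlorobenzoyl chloride, Et3N, DMAP, PhMe) to give 19.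

**Further compounds**
F1 | step 13 | (E)-alkenylboronate of 19 (pinacolboryl on C6) | CC[Si](CC)(CC)O[C@H](C[C@@H](OC(=O)[C@@]2(C)O[C@@H]2C)C(C)(C)/C=C/B2OC(C)(C)C(C)(C)O2)[C@]1(C)CC(C)=CC1=O
F2 | step 13 | triethylsilyl dienol ether of F1 | CC[Si](CC)(CC)O[C@H](C[C@@H](OC(=O)[C@@]2(C)O[C@@H]2C)C(C)(C)/C=C/B2OC(C)(C)C(C)(C)O2)[C@]1(C)C=C(C)C=C1O[Si](CC)(CC)CC
F3 | step 13 | 6-endo-pinacolboronate cycloadduct (22 with Bpin in place of NO2) | CC[Si](CC)(CC)O[C@@H]1C[C@@H](OC(=O)[C@@]2(C)O[C@@H]2C)C(C)(C)[C@@H]2[C@@H](B4OC(C)(C)C(C)(C)O4)[C@@]3(O[Si](CC)(CC)CC)C=C(C)[C@@H]2[C@]31C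
F4 | step 13 | 6-endo-alcohol (22 with OH in place of NO2) | CC[Si](CC)(CC)O[C@@H]1C[C@@H](OC(=O)[C@@]2(C)O[C@@H]2C)C(C)(C)[C@@H]2[C@@H](O)[C@@]3(O[Si](CC)(CC)CC)C=C(C)[C@@H]2[C@]31C
F5 | step 13 | 6-endo-methanesulfonate of F4 | CC[Si](CC)(CC)O[C@@H]1C[C@@H](OC(=O)[C@@]2(C)O[C@@H]2C)C(C)(C)[C@@H]2[C@@H](OS(C)(=O)=O)[C@@]3(O[Si](CC)(CC)CC)C=C(C)[C@@H]2[C@]31C
F6 | step 11 | bicyclic nitro enone (C10–C5 bond formed, CH2NO2 on C5, cyclopentenone intact) | CC[Si](CC)(CC)O[C@@H]1C[C@@H](OC(=O)[C@@]2(C)O[C@@H]2C)C(C)(C)[C@H](C[N+](=O)[O-])[C@@H]2C(C)=CC(=O)[C@@]21C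
F7 | step 8 | (1R,3R)-1-hydroxy-4,4-dimethyl-1-[(1S)-1,4-dimethyl-2-oxocyclopent-3-en-1-yl]hex-5-en-3-yl acetate | O[C@H](C[C@@H](OC(C)=O)C(C)(C)C=C)[C@]1(C)CC(C)=CC1=O
F8 | step 8 | C1 triethylsilyl ether of F7 | CC[Si](CC)(CC)O[C@H](C[C@@H](OC(C)=O)C(C)(C)C=C)[C@]1(C)CC(C)=CC1=O
F9 | step 8 | (5S)-5-[(1R,3R)-3-hydroxy-4,4-dimethyl-1-(triethylsilyloxy)hex-5-en-1-yl]-3,5-dimethylcyclopent-2-en-1-one | CC[Si](CC)(CC)O[C@H](C[C@@H](O)C(C)(C)C=C)[C@]1(C)CC(C)=CC1=O
F10 | step 8 | (2S,3R)-2,3-dimethyloxirane-2-carboxylic acid | OC(=O)[C@@]1(C)O[C@@H]1C
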